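The constant you want first is how fast a warm flask empties itself of X, and cedar shows it. At −8 °C, cedar's X stops rising and stands near 2.17% while J is still fed. Divide that standing X by the feed, the whole charge over 30 min. This gives the hold-up life of X, the time a portion of X stays where feed and loss balance (a steady-state approximation): 0.650 min. I assume each portion of fed J passes through X. A frozen X would read the same in cedar, so losing X is my reading, not a proof.

common to all: J 0.050 M (fed, over 30 min)

| run | E | L | temperature | remark | time |
|---|---|---|---|---|---|
| oak | 2.5 mM | 6.7 mM | −30 °C | run made earlier |  |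
| cedar | 2.5 mM | 15 mM | −8 °C | run made earlier |  |
| delta | 2.50 mM | 10 mM |  | at −40 °C until 15 min, from then on at 0 °C | 30 min |
| alpha | 2.50 mM | 10 mM |  | at −40 °C throughout | 30 min |

- oak (time / min: X / %, J / %): 2.50: 1.9, 6.0; 5.00: 5.7, 8.2; 8.00: 11.6, 9.6; 10.0: 15.2, 10.3; 12.0: 19.9, 10.6; 15.0: 24.5, 11.3; 20.0: 32.1, 11.9
- cedar (time / min: X / %, J / %): 0.833: 0.9, 1.4; 1.50: 2.2, 1.4; 2.50: 2.8, 0.6; 3.00: 1.6, 1.2; 4.00: 2.2, 0.8; 5.00: 2.1, 0.9; 6.00: 2.2, 0.4

(scatter of a reading: 0.3 percentage points)

- percentages count the whole charge, also what has not yet gone in

* which one finishes higher in amount of X, in percent of the J charged ("neither" within 2 percentage points) (delta / alpha / neither)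
* amount of X at the end, in percent of the J charged, delta
* amount of X at the end, in percent of the J charged, alpha

Now turn the settings by hand.

1. Temperature. Delta goes to 0 °C, warmer than cedar, so I take its life as no longer than 0.650 min. The 15.0 min after the change are 23.1 lives, so the X standing at the change does not count at the end. Delta should then hold the feed times the life, below 2.17%.

2. L. The level c_X = feed × life has no c_L in it. Oak and cedar differ in temperature as well as in L, so they do not test this.

3. E. The level has no c_E in it either. Oak and cedar share one charge of E, so they show nothing here.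

4. Staying cold. Alpha stays at −40 °C, colder than oak, and oak's X was still rising at 20.0 min, at 32.1%. I see no level there and accept the forecast's value for alpha.

The forecast says alpha finishes higher, with 31% for delta and 60% for alpha, reasoning “so X itself looks stable”. My reckoning shares its choice and its alpha, but puts delta below 2.17%.

    Z → L + X (k = 0.0260 /s, Ea = 68.0 kJ/mol)
    2 Z → G (k = 0.130 /M/s, Ea = 38.0 kJ/mol)
    J + E → Q (k = 0.220 /M/s, Ea = 36.0 kJ/mol)
    J + L → Z (k = 0.280 /M/s, Ea = 42.0 kJ/mol)
    X → D (k = 1.80 × 10⁻⁴ /s, Ea = 77.0 kJ/mol)
    (constants at −40 °C)

Delta ends at 0.912% and alpha at 62.3%, so alpha finishes higher. At the change, at 15.0 min, delta had 25.0% of X. At 30.0 min delta holds 93.3% of D. Its level times the dosing time gives a hold-up life of 0.274 min at 0 °C, shorter than cedar's 0.650 min. The neighbour of delta with E cut to 6.3 × 10⁻⁴ M ends at 0.917% of X, a hold-up life of 0.275 min.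

(The earlier runs and the new flask stem from a simulated flask for an exercise; scatter was added.)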